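**Retrosynthetic overview**

1. The bond between the ring A carbonyl carbon and C3 of the tetrahydropyran (ring B) is cut together with the C4–H bond: a ring A aroyl radical (from a phenyl selenoester) adds to a 4-styryl-3,6-dihydro-2H-pyran.
2. Enabling feature: in ring B the acyl-bearing C3 and the (E)-styryl-bearing C4 are adjacent, so removing the acyl group from C3 and H from C4 leaves a conjugated 1-aryl-1,3-diene (C3=C4–CH=CH–Ar). The C2 aryl group, 2,6-trans to the C6 chain, is pseudo-axial and shields one face of that diene.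
3. Diene fragment: ring B is the only ring that is built, by a catalytic asymmetric hetero-Diels–Alder reaction (sets C6); aryl conjugate addition/enolate triflation (sets C2, trans) and Suzuki coupling follow.
4. Ring A fragment: Mitsunobu etherification of 2,4-dihydroxy-6-methoxybenzaldehyde with a syn-1,3-diol-derived allylic alcohol (boron aldol, oxazaborolidine reduction), then aromatic Claisen rearrangement with 1,3-chirality transfer to set the diarylmethine centre; oxidation to the selenoester.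
5. End game: the radical coupling sets C3 and C4 by relay from C2/C6; one global desilylation gives the target.

Key step: step 17

Abbreviations: TBS = tert-butyldimethylsilyl (TBSO = its ether), Tf = trifluoromethanesulfonyl, Ipc = isopinocampheyl; ring B atoms are numbered O1, C2 (aryl), C3 (acyl), C4 (styryl), C5, C6 (arylethyl) throughout.

Assumption: the antipodes of (R)-BINOL, (−)-Ipc2BCl and the (R)-oxazaborolidine are assigned from the usual facial-selectivity models of these reagents; the other antipode would be taken if the sense proved opposite.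

**Route**

Step 1
Reactants: 1 methyl 3-(4-hydroxyphenyl)propanoate
Product: 2 methyl 3-[4-(TBSO)phenyl]propanoate
Conditions: TBSCl, imidazole, DMF, rt
Reagents that add atoms: tert-butyldimethylsilyl chloride, CC(C)(C)[Si](C)(C)Cl
Why: Imidazole-promoted silyl ether formation masks the phenol for the organometallic and radical steps and is removable by fluoride at the end.

Step 2
Reactants: 2 methyl 3-[4-(TBSO)phenyl]propanoate
Product: 3 3-[4-(TBSO)phenyl]propanal
Conditions: iBu2AlH, CH2Cl2, −78 °C; Rochelle salt work-up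
Reagents that add atoms: none
Why: Partial hydride reduction of the ester at low temperature should stop at the aldehyde because the tetrahedral aluminium hemiacetal survives until work-up.

Step 3
Reactants: 3 3-[4-(TBSO)phenyl]propanal; 4 (E)-1-methoxy-3-(trimethylsilyloxy)buta-1,3-diene
Product: 6 (2S)-2-{2-[4-(TBSO)phenyl]ethyl}-2,3-dihydro-4H-pyran-4-one, via Mukaiyama aldol adduct 5 (not isolated)
Conditions: (R)-BINOL (20 mol%), Ti(OiPr)4 (10 mol%), 4 Å molecular sieves, Et2O, −20 °C; then CF3CO2H, CH2Cl2, 0 °C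
Reagents that add atoms: none
Why: Catalytic asymmetric hetero-Diels–Alder reaction (Mukaiyama aldol/cyclisation pathway) in which the BINOL–titanium Lewis acid should direct the diene to the Re face of the aldehyde and so set C6 (S) before acid closes ring B with loss of methanol.

Step 4
Reactants: 6 (2S)-2-{2-[4-(TBSO)phenyl]ethyl}-2,3-dihydro-4H-pyran-4-one; 7 4-(TBSO)phenylmagnesium bromide
Product: 9 (2S,6R)-6-[4-(TBSO)phenyl]-2-{2-[4-(TBSO)phenyl]ethyl}-3,6-dihydro-2H-pyran-4-yl triflate, via magnesium enolate 8 (not isolated)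
Conditions: CuBr·SMe2 (20 mol%), THF, −78 → −40 °C; then N-(5-chloropyridin-2-yl)bis(triflyl)imide, −78 → 0 °C
Reagents that add atoms: N-(5-chloropyridin-2-yl)-1,1,1-trifluoro-N-(trifluoromethylsulfonyl)methanesulfonamide, O=S(=O)(N(c1ccc(Cl)cn1)S(=O)(=O)C(F)(F)F)C(F)(F)F
Why: Copper-catalysed conjugate addition should occur by axial attack on the half-chair enone anti to the pseudo-equatorial C6 chain (new C2 centre, 2,6-trans), and the regiodefined enolate is O-triflated in the same flask.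

Step 5
Reactants: 10 tert-butyl(4-iodophenoxy)dimethylsilane; 11 4,4,5,5-tetramethyl-2-vinyl-1,3,2-dioxaborolane
Product: 12 (E)-2-{2-[4-(TBSO)phenyl]ethenyl}-4,4,5,5-tetramethyl-1,3,2-dioxaborolane
Conditions: Pd(OAc)2 (5 mol%), PPh3 (12 mol%), n-Bu3N, toluene, 100 °C
Reagents that add atoms: none
Why: Heck–Mizoroki reaction of the aryl iodide with the vinylboronate (syn-carbopalladation, syn-β-hydride elimination) should give the (E)-alkenylboronate with the carbon–boron bond intact.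

Step 6
Reactants: 9 (2S,6R)-6-[4-(TBSO)phenyl]-2-{2-[4-(TBSO)phenyl]ethyl}-3,6-dihydro-2H-pyran-4-yl triflate; 12 (E)-2-{2-[4-(TBSO)phenyl]ethenyl}-4,4,5,5-tetramethyl-1,3,2-dioxaborolane
Product: 13 (2S,6R)-6-[4-(TBSO)phenyl]-2-{2-[4-(TBSO)phenyl]ethyl}-4-{(E)-2-[4-(TBSO)phenyl]ethenyl}-3,6-dihydro-2H-pyran
Conditions: Pd(PPh3)4 (5 mol%), K3PO4, THF/H2O, 40 °C
Reagents that add atoms: none
Why: Suzuki–Miyaura coupling of the enol triflate with the alkenylboronate proceeds with retention of both alkene geometries and should give the conjugated diene.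

Step 7
Reactants: 14 (E)-4-(4-hydroxyphenyl)but-3-en-2-one
Product: 15 (E)-4-(4-acetoxyphenyl)but-3-en-2-one
Conditions: Ac2O, pyridine, DMAP (cat.), CH2Cl2, rt
Reagents that add atoms: acetic anhydride, CC(=O)OC(C)=O
Why: Acetylation turns the strongly donating phenol into a weakly withdrawing ester, which should later suppress ionisation of the cinnamyl-type carbinol in the Mitsunobu and Claisen steps.

Step 8
Reactants: 15 (E)-4-(4-acetoxyphenyl)but-3-en-2-one; 3 3-[4-(TBSO)phenyl]propanal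
Product: 17 (1E,5S)-1-(4-acetoxyphenyl)-5-hydroxy-7-[4-(TBSO)phenyl]hept-1-en-3-one, via boron enolate 16 (not isolated)
Conditions: (−)-Ipc2BCl, Et3N, Et2O, −78 → 0 °C; then 3, −78 → −20 °C; then H2O2, pH 7 buffer, MeOH, 0 °C
Reagents that add atoms: none
Why: Boron-mediated asymmetric aldol reaction in which the diisopinocampheylboron enolate of the methyl ketone should add to the Re face of the aldehyde under reagent control and set the carbinol centre (S).

Step 9
Reactants: 17 (1E,5S)-1-(4-acetoxyphenyl)-5-hydroxy-7-[4-(TBSO)phenyl]hept-1-en-3-one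
Product: 18 (1E,5S)-1-(4-acetoxyphenyl)-5-(TBSO)-7-[4-(TBSO)phenyl]hept-1-en-3-one
Conditions: TBSOTf, 2,6-lutidine, CH2Cl2, −78 °C
Reagents that add atoms: tert-butyldimethylsilyl triflate, CC(C)(C)[Si](C)(C)OS(=O)(=O)C(F)(F)F
Why: Silyl triflate/lutidine silylation at low temperature should protect the β-hydroxyl without β-elimination or enol silylation.

Step 10
Reactants: 18 (1E,5S)-1-(4-acetoxyphenyl)-5-(TBSO)-7-[4-(TBSO)phenyl]hept-1-en-3-one
Product: 19 4-{(1E,3S,5S)-3-hydroxy-5-(TBSO)-7-[4-(TBSO)phenyl]hept-1-en-1-yl}phenyl acetate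
Conditions: (R)-2-methyl-CBS-oxazaborolidine (20 mol%), BH3·SMe2, THF, −30 °C
Reagents that add atoms: none
Why: Corey–Bakshi–Shibata reduction delivers hydride 1,2 to the enone under catalyst control to give the (3S)-allylic alcohol (syn to the 5-silyloxy group), so that any minor aldol enantiomer becomes a separable diastereomer.

Step 11
Reactants: 19 4-{(1E,3S,5S)-3-hydroxy-5-(TBSO)-7-[4-(TBSO)phenyl]hept-1-en-1-yl}phenyl acetate; 20 2,4-dihydroxy-6-methoxybenzaldehyde
Product: 21 4-{[(1E,3R,5S)-1-(4-acetoxyphenyl)-5-(TBSO)-7-[4-(TBSO)phenyl]hept-1-en-3-yl]oxy}-2-hydroxy-6-methoxybenzaldehyde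
Conditions: PPh3, DIAD, toluene, 0 °C
Reagents that add atoms: none
Why: Mitsunobu etherification with the more acidic, non-chelated 4-OH of the salicylaldehyde should proceed by SN2 with inversion to the (3R)-aryl ether.

Step 12
Reactants: 21 4-{[(1E,3R,5S)-1-(4-acetoxyphenyl)-5-(TBSO)-7-[4-(TBSO)phenyl]hept-1-en-3-yl]oxy}-2-hydroxy-6-methoxybenzaldehyde
Product: 22 3-{(1R,2E,5S)-1-(4-acetoxyphenyl)-5-(TBSO)-7-[4-(TBSO)phenyl]hept-2-en-1-yl}-2,4-dihydroxy-6-methoxybenzaldehyde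
Conditions: N,N-diethylaniline, 170 °C, sealed tube
Reagents that add atoms: none
Why: Aromatic Claisen rearrangement through a chair transition state with the C4 chain equatorial should transfer chirality suprafacially from C3–O to the new benzylic carbon (R) and give the (E)-alkene, with migration directed to the ring carbon between the two oxygens by bond fixation in the hydrogen-bonded salicylaldehyde.

Step 13
Reactants: 22 3-{(1R,2E,5S)-1-(4-acetoxyphenyl)-5-(TBSO)-7-[4-(TBSO)phenyl]hept-2-en-1-yl}-2,4-dihydroxy-6-methoxybenzaldehyde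
Product: 23 2,4-dihydroxy-3-[(1R,2E,5S)-1,7-bis(4-hydroxyphenyl)-5-(TBSO)hept-2-en-1-yl]-6-methoxybenzaldehyde
Conditions: K2CO3, MeOH, 0 °C → rt
Reagents that add atoms: none
Why: Carbonate-mediated methanolysis (transesterification and aryl silyl ether cleavage) should free the two side-chain phenols while the secondary alkyl silyl ether stays.

Step 14
Reactants: 23 2,4-dihydroxy-3-[(1R,2E,5S)-1,7-bis(4-hydroxyphenyl)-5-(TBSO)hept-2-en-1-yl]-6-methoxybenzaldehyde
Product: 24 2-hydroxy-6-methoxy-4-(TBSO)-3-{(1R,2E,5S)-5-(TBSO)-1,7-bis[4-(TBSO)phenyl]hept-2-en-1-yl}benzaldehyde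
Conditions: TBSCl (3.3 equiv), imidazole, DMF, 0 °C → rt
Reagents that add atoms: tert-butyldimethylsilyl chloride, CC(C)(C)[Si](C)(C)Cl
Why: Imidazole-promoted silylation should cap the three free phenols while the 2-OH, hydrogen-bonded to the formyl group and flanked on both sides, does not react.

Step 15
Reactants: 24 2-hydroxy-6-methoxy-4-(TBSO)-3-{(1R,2E,5S)-5-(TBSO)-1,7-bis[4-(TBSO)phenyl]hept-2-en-1-yl}benzaldehyde
Product: 25 2-hydroxy-6-methoxy-4-(TBSO)-3-{(1R,2E,5S)-5-(TBSO)-1,7-bis[4-(TBSO)phenyl]hept-2-en-1-yl}benzoic acid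
Conditions: NaClO2, NaH2PO4, 2-methyl-2-butene, t-BuOH/H2O, 0 °C → rt
Reagents that add atoms: sodium chlorite, [Na+].[O-]Cl=O
Why: Pinnick oxidation converts the aldehyde to the acid with chlorous acid while excess 2-methyl-2-butene traps hypochlorous acid and so should spare the alkene and the electron-rich arenes.

Step 16
Reactants: 25 2-hydroxy-6-methoxy-4-(TBSO)-3-{(1R,2E,5S)-5-(TBSO)-1,7-bis[4-(TBSO)phenyl]hept-2-en-1-yl}benzoic acid
Product: 26 Se-phenyl 2-hydroxy-6-methoxy-4-(TBSO)-3-{(1R,2E,5S)-5-(TBSO)-1,7-bis[4-(TBSO)phenyl]hept-2-en-1-yl}benzenecarboselenoate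
Conditions: (PhSe)2, PBu3, CH2Cl2, 0 °C → rt
Reagents that add atoms: diphenyl diselenide, c1ccc([Se][Se]c2ccccc2)cc1
Why: Phosphine/diselenide selenoesterification (acyloxyphosphonium ion captured by benzeneselenolate) should give the acyl radical precursor under neutral conditions.

Step 17
Reactants: 26 Se-phenyl 2-hydroxy-6-methoxy-4-(TBSO)-3-{(1R,2E,5S)-5-(TBSO)-1,7-bis[4-(TBSO)phenyl]hept-2-en-1-yl}benzenecarboselenoate; 13 (2S,6R)-6-[4-(TBSO)phenyl]-2-{2-[4-(TBSO)phenyl]ethyl}-4-{(E)-2-[4-(TBSO)phenyl]ethenyl}-3,6-dihydro-2H-pyran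
Product: 27 hepta-TBS ether of blepharocalyxin B (all phenols except the ketone-chelated 2-OH of ring A, and the secondary alcohol, silylated; ring B 2R,3R,4S,6S)
Conditions: Bu3SnH (1.3 equiv, syringe pump, 8 h), AIBN (0.3 equiv, in portions), 13 (1.5 equiv), benzene (0.1 M), 80 °C
Reagents that add atoms: none
Why: Proposed new method: Bu3Sn• abstracts the PhSe group of 26 to give the ring A aroyl radical, which should add to the ring terminus C3 of the 1-aryl-1,3-diene of 13 to give a C4–Cα–Cβ allyl/benzyl radical that takes hydrogen from Bu3SnH at C4 and so carries the chain (net anti 1,2-hydroacylation of C3=C4); the closest known reaction type is the tin-hydride-mediated intermolecular addition of selenoester-derived acyl radicals to activated alkenes (Giese-type hydroacylation). No ring is closed; the step forms the carbonyl–C3 bond and the C4–H bond. C3 is controlled by the pseudo-axial C2 aryl group (2,6-trans to the equatorial C6 chain), which shields one face of the half-chair so that the acyl group enters anti to it and ends axial. C4 is controlled by this new axial acyl group: allylic strain with the exocyclic allyl radical keeps it axial, hydrogen is delivered anti to it, and the regenerated (E)-styryl group becomes equatorial, cis to the acyl group and to the C6 chain, whereas delivery from the other face would force the styryl group into a 1,3-diaxial clash with the C2 aryl group. The step needs attack at C3 and not at Cβ (secured by formation of the more delocalised radical), hydrogen transfer to C4 and not to Cβ (secured by the late transition state that restores the aryl-conjugated alkene) and addition faster than reduction of the aroyl radical (secured by syringe-pump addition of Bu3SnH and an excess of diene).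

Step 18
Reactants: 27 hepta-TBS ether of blepharocalyxin B
Product: 28 blepharocalyxin B
Conditions: HF·pyridine, pyridine, THF, 0 °C → rt
Reagents that add atoms: none
Why: Fluoride-mediated desilylation under buffered, weakly acidic conditions should remove all seven silyl groups without enolising C3 (retro-oxa-Michael) or ionising the benzylic C2–O bond.

**Compound list**

1 | methyl 3-(4-hydroxyphenyl)propanoate | COC(=O)CCc1ccc(O)cc1 | starting material
2 | methyl 3-[4-(TBSO)phenyl]propanoate | COC(=O)CCc1ccc(O[Si](C)(C)C(C)(C)C)cc1 | intermediate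
3 | 3-[4-(TBSO)phenyl]propanal | O=CCCc1ccc(O[Si](C)(C)C(C)(C)C)cc1 | intermediate
4 | (E)-1-methoxy-3-(trimethylsilyloxy)buta-1,3-diene | CO/C=C/C(=C)O[Si](C)(C)C | starting material
5 | (1E,5S)-1-methoxy-5-(trimethylsilyloxy)-7-[4-(TBSO)phenyl]hept-1-en-3-one (Mukaiyama aldol adduct) | CO/C=C/C(=O)C[C@@H](O[Si](C)(C)C)CCc1ccc(O[Si](C)(C)C(C)(C)C)cc1 | intermediate
6 | (2S)-2-{2-[4-(TBSO)phenyl]ethyl}-2,3-dihydro-4H-pyran-4-one | O=C1C=CO[C@@H](CCc2ccc(O[Si](C)(C)C(C)(C)C)cc2)C1 | intermediate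
7 | 4-(TBSO)phenylmagnesium bromide | CC(C)(C)[Si](C)(C)Oc1ccc([Mg]Br)cc1 | starting material
8 | bromomagnesium C3=C4 enolate of (2R,6S)-2-[4-(TBSO)phenyl]-6-{2-[4-(TBSO)phenyl]ethyl}oxan-4-one | Br[Mg]OC1=C[C@H](c2ccc(O[Si](C)(C)C(C)(C)C)cc2)O[C@@H](CCc2ccc(O[Si](C)(C)C(C)(C)C)cc2)C1 | intermediate
9 | (2S,6R)-6-[4-(TBSO)phenyl]-2-{2-[4-(TBSO)phenyl]ethyl}-3,6-dihydro-2H-pyran-4-yl triflate | O=S(=O)(OC1=C[C@H](c2ccc(O[Si](C)(C)C(C)(C)C)cc2)O[C@@H](CCc2ccc(O[Si](C)(C)C(C)(C)C)cc2)C1)C(F)(F)F | intermediate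
10 | tert-butyl(4-iodophenoxy)dimethylsilane | CC(C)(C)[Si](C)(C)Oc1ccc(I)cc1 | starting material
11 | 4,4,5,5-tetramethyl-2-vinyl-1,3,2-dioxaborolane | C=CB1OC(C)(C)C(C)(C)O1 | starting material
12 | (E)-2-{2-[4-(TBSO)phenyl]ethenyl}-4,4,5,5-tetramethyl-1,3,2-dioxaborolane | CC(C)(C)[Si](C)(C)Oc1ccc(/C=C/B2OC(C)(C)C(C)(C)O2)cc1 | intermediate
13 | (2S,6R)-6-[4-(TBSO)phenyl]-2-{2-[4-(TBSO)phenyl]ethyl}-4-{(E)-2-[4-(TBSO)phenyl]ethenyl}-3,6-dihydro-2H-pyran | CC(C)(C)[Si](C)(C)Oc1ccc(/C=C/C2=C[C@H](c3ccc(O[Si](C)(C)C(C)(C)C)cc3)O[C@@H](CCc3ccc(O[Si](C)(C)C(C)(C)C)cc3)C2)cc1 | intermediate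
14 | (E)-4-(4-hydroxyphenyl)but-3-en-2-one | CC(=O)/C=C/c1ccc(O)cc1 | starting material
15 | (E)-4-(4-acetoxyphenyl)but-3-en-2-one | CC(=O)/C=C/c1ccc(OC(C)=O)cc1 | intermediate
16 | diisopinocampheylboron enolate of 15 (Ipc from (+)-α-pinene) | C=C(/C=C/c1ccc(OC(C)=O)cc1)OB([C@@H]1C[C@@H]2C[C@H]([C@H]1C)C2(C)C)[C@@H]1C[C@@H]2C[C@H]([C@H]1C)C2(C)C | intermediate
17 | (1E,5S)-1-(4-acetoxyphenyl)-5-hydroxy-7-[4-(TBSO)phenyl]hept-1-en-3-one | CC(=O)Oc1ccc(/C=C/C(=O)C[C@@H](O)CCc2ccc(O[Si](C)(C)C(C)(C)C)cc2)cc1 | intermediate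
18 | (1E,5S)-1-(4-acetoxyphenyl)-5-(TBSO)-7-[4-(TBSO)phenyl]hept-1-en-3-one | CC(=O)Oc1ccc(/C=C/C(=O)C[C@@H](O[Si](C)(C)C(C)(C)C)CCc2ccc(O[Si](C)(C)C(C)(C)C)cc2)cc1 | intermediate
19 | 4-{(1E,3S,5S)-3-hydroxy-5-(TBSO)-7-[4-(TBSO)phenyl]hept-1-en-1-yl}phenyl acetate | CC(=O)Oc1ccc(/C=C/[C@@H](O)C[C@@H](O[Si](C)(C)C(C)(C)C)CCc2ccc(O[Si](C)(C)C(C)(C)C)cc2)cc1 | intermediate
20 | 2,4-dihydroxy-6-methoxybenzaldehyde | COc1cc(O)cc(O)c1C=O | starting material
21 | 4-{[(1E,3R,5S)-1-(4-acetoxyphenyl)-5-(TBSO)-7-[4-(TBSO)phenyl]hept-1-en-3-yl]oxy}-2-hydroxy-6-methoxybenzaldehyde | COc1cc(O[C@@H](/C=C/c2ccc(OC(C)=O)cc2)C[C@@H](O[Si](C)(C)C(C)(C)C)CCc2ccc(O[Si](C)(C)C(C)(C)C)cc2)cc(O)c1C=O | intermediate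
22 | 3-{(1R,2E,5S)-1-(4-acetoxyphenyl)-5-(TBSO)-7-[4-(TBSO)phenyl]hept-2-en-1-yl}-2,4-dihydroxy-6-methoxybenzaldehyde | COc1cc(O)c([C@H](/C=C/C[C@@H](O[Si](C)(C)C(C)(C)C)CCc2ccc(O[Si](C)(C)C(C)(C)C)cc2)c2ccc(OC(C)=O)cc2)c(O)c1C=O | intermediate
23 | 2,4-dihydroxy-3-[(1R,2E,5S)-1,7-bis(4-hydroxyphenyl)-5-(TBSO)hept-2-en-1-yl]-6-methoxybenzaldehyde | COc1cc(O)c([C@H](/C=C/C[C@@H](O[Si](C)(C)C(C)(C)C)CCc2ccc(O)cc2)c2ccc(O)cc2)c(O)c1C=O | intermediate
24 | 2-hydroxy-6-methoxy-4-(TBSO)-3-{(1R,2E,5S)-5-(TBSO)-1,7-bis[4-(TBSO)phenyl]hept-2-en-1-yl}benzaldehyde | COc1cc(O[Si](C)(C)C(C)(C)C)c([C@H](/C=C/C[C@@H](O[Si](C)(C)C(C)(C)C)CCc2ccc(O[Si](C)(C)C(C)(C)C)cc2)c2ccc(O[Si](C)(C)C(C)(C)C)cc2)c(O)c1C=O | intermediate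
25 | 2-hydroxy-6-methoxy-4-(TBSO)-3-{(1R,2E,5S)-5-(TBSO)-1,7-bis[4-(TBSO)phenyl]hept-2-en-1-yl}benzoic acid | COc1cc(O[Si](C)(C)C(C)(C)C)c([C@H](/C=C/C[C@@H](O[Si](C)(C)C(C)(C)C)CCc2ccc(O[Si](C)(C)C(C)(C)C)cc2)c2ccc(O[Si](C)(C)C(C)(C)C)cc2)c(O)c1C(=O)O | intermediate
26 | Se-phenyl 2-hydroxy-6-methoxy-4-(TBSO)-3-{(1R,2E,5S)-5-(TBSO)-1,7-bis[4-(TBSO)phenyl]hept-2-en-1-yl}benzenecarboselenoate | COc1cc(O[Si](C)(C)C(C)(C)C)c([C@H](/C=C/C[C@@H](O[Si](C)(C)C(C)(C)C)CCc2ccc(O[Si](C)(C)C(C)(C)C)cc2)c2ccc(O[Si](C)(C)C(C)(C)C)cc2)c(O)c1C(=O)[Se]c1ccccc1 | intermediate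
27 | hepta-TBS ether of blepharocalyxin B: {(2R,3R,4S,6S)-2-[4-(TBSO)phenyl]-6-{2-[4-(TBSO)phenyl]ethyl}-4-{(E)-2-[4-(TBSO)phenyl]ethenyl}oxan-3-yl}(2-hydroxy-6-methoxy-4-(TBSO)-3-{(1R,2E,5S)-5-(TBSO)-1,7-bis[4-(TBSO)phenyl]hept-2-en-1-yl}phenyl)methanone | COc1cc(O[Si](C)(C)C(C)(C)C)c([C@H](/C=C/C[C@@H](O[Si](C)(C)C(C)(C)C)CCc2ccc(O[Si](C)(C)C(C)(C)C)cc2)c2ccc(O[Si](C)(C)C(C)(C)C)cc2)c(O)c1C(=O)[C@@H]1[C@H](/C=C/c2ccc(O[Si](C)(C)C(C)(C)C)cc2)C[C@H](CCc2ccc(O[Si](C)(C)C(C)(C)C)cc2)O[C@H]1c1ccc(O[Si](C)(C)C(C)(C)C)cc1 | intermediate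
28 | blepharocalyxin B: {(2R,3R,4S,6S)-2-(4-hydroxyphenyl)-6-[2-(4-hydroxyphenyl)ethyl]-4-[(E)-2-(4-hydroxyphenyl)ethenyl]oxan-3-yl}{2,4-dihydroxy-3-[(1R,2E,5S)-5-hydroxy-1,7-bis(4-hydroxyphenyl)hept-2-en-1-yl]-6-methoxyphenyl}methanone | COc1cc(O)c([C@H](/C=C/C[C@@H](O)CCc2ccc(O)cc2)c2ccc(O)cc2)c(O)c1C(=O)[C@@H]1[C@H](/C=C/c2ccc(O)cc2)C[C@H](CCc2ccc(O)cc2)O[C@H]1c1ccc(O)cc1 | target

**Step count and risk**

Total step count: 18. Longest linear sequence: 13 steps (1, 2, 8, 9, 10, 11, 12, 13, 14, 15, 16, 17, 18).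

Steps most likely to fail:

Step 17 (proposed new method). What may go wrong: hydrogen transfer to the benzylic terminus of the allyl radical (1,4-adduct with the alkene out of conjugation), reduction of the aroyl radical to the aldehyde before it adds, short chains with the stabilised adduct radical, or erosion of facial control at C3 or C4. Fallback with known chemistry, changing the acceptor to a classical Giese acceptor: setting out from enol triflate 9, palladium-catalysed reductive carbonylation (Pd(PPh3)4, CO, Bu3SnH, THF, 50 °C) would give (2S,6R)-6-[4-(TBSO)phenyl]-2-{2-[4-(TBSO)phenyl]ethyl}-3,6-dihydro-2H-pyran-4-carbaldehyde F1. Tin-hydride-mediated conjugate addition of the aroyl radical from selenoester 26 to this enal (Bu3SnH, AIBN, benzene, 80 °C) should give the C3-aroyl C4-formyl oxane F2; attack is anti to the C2 aryl group and hydrogen transfer to the α-formyl radical is anti to the new acyl group. Horner–Wadsworth–Emmons olefination with diethyl [4-(TBSO)benzyl]phosphonate F3 (from the benzyl bromide and triethyl phosphite; LiN(SiMe3)2 in excess, THF, −78 °C) would install the (E)-styryl group, and the route is rejoined at 27.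

Step 12. What may go wrong: migration of the allyl unit to C5 (between the ether oxygen and the methoxy group) in place of C3, ionisation and recombination of the cinnamyl-type ether with loss of chirality transfer, or thermal cyclisation of the new ortho-hydroxyl onto the alkene. Fallback, replacing the sigmatropic shift by an anti-selective SN2' allylic substitution on a symmetric arene: setting out from allylic alcohol 19, esterification (picolinic acid, DCC, DMAP) would give the (1E,3S,5S)-hept-1-en-3-yl pyridine-2-carboxylate F4. 1-Methoxy-3,5-bis(methoxymethoxy)benzene F5 (from 5-methoxyresorcinol and chloromethyl methyl ether) would be lithiated between the two acetal oxygens (n-BuLi) and transmetallated (MgBr2·OEt2, CuBr·SMe2) to [4-methoxy-2,6-bis(methoxymethoxy)phenyl]copper F6. Picolinate-directed anti-SN2' substitution of F4 by F6 should give the (1R,2E,5S)-diarylmethine bis(methoxymethyl) ether F7; because this arene is symmetric, no regiochemical question arises. Cleavage of the two acetals (ZnBr2, n-PrSH, CH2Cl2) would give the 2-substituted 5-methoxyresorcinol F8, and Vilsmeier–Haack formylation (POCl3, DMF; the two free ring positions are equivalent) rejoins the route at 22.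

Step 11. What may go wrong: SN2' attack of the phenol at the benzylic terminus, or ionisation of the oxyphosphonium intermediate, either of which would scramble the position and configuration of the ether. Fallback, replacing SN2 inversion by a π-allyl palladium substitution with net retention: setting out from enone 18, reduction with the (S)-oxazaborolidine and BH3·SMe2 would give the (1E,3R,5S)-allylic alcohol F9 and methyl chloroformate/pyridine its methyl carbonate F10. Pd(PPh3)4 (zerovalent palladium) with phenol 20 in THF should ionise the carbonate with inversion; the phenoxide then attacks anti to palladium at the allyl terminus remote from the aryl group, which keeps the styrene conjugation, and the route is rejoined at 21.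

**Further compounds**

F1 | step 17 | (2S,6R)-6-[4-(TBSO)phenyl]-2-{2-[4-(TBSO)phenyl]ethyl}-3,6-dihydro-2H-pyran-4-carbaldehyde | O=CC1=C[C@H](c2ccc(O[Si](C)(C)C(C)(C)C)cc2)O[C@@H](CCc2ccc(O[Si](C)(C)C(C)(C)C)cc2)C1
F2 | step 17 | (2R,3R,4R,6S)-3-aroyl-4-formyl oxane (27 with CHO in place of the styryl group) | COc1cc(O[Si](C)(C)C(C)(C)C)c([C@H](/C=C/C[C@@H](O[Si](C)(C)C(C)(C)C)CCc2ccc(O[Si](C)(C)C(C)(C)C)cc2)c2ccc(O[Si](C)(C)C(C)(C)C)cc2)c(O)c1C(=O)[C@@H]1[C@H](C=O)C[C@H](CCc2ccc(O[Si](C)(C)C(C)(C)C)cc2)O[C@H]1c1ccc(O[Si](C)(C)C(C)(C)C)cc1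
F3 | step 17 | diethyl [4-(TBSO)benzyl]phosphonate | CCOP(=O)(Cc1ccc(O[Si](C)(C)C(C)(C)C)cc1)OCC
F4 | step 12 | (1E,3S,5S)-1-(4-acetoxyphenyl)-5-(TBSO)-7-[4-(TBSO)phenyl]hept-1-en-3-yl pyridine-2-carboxylate | CC(=O)Oc1ccc(/C=C/[C@@H](OC(=O)c2ccccn2)C[C@@H](O[Si](C)(C)C(C)(C)C)CCc2ccc(O[Si](C)(C)C(C)(C)C)cc2)cc1
F5 | step 12 | 1-methoxy-3,5-bis(methoxymethoxy)benzene | COCOc1cc(OC)cc(OCOC)c1
F6 | step 12 | [4-methoxy-2,6-bis(methoxymethoxy)phenyl]copper | COCOc1cc(OC)cc(OCOC)c1[Cu]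
F7 | step 12 | 4-{(1R,2E,5S)-5-(TBSO)-1-[4-methoxy-2,6-bis(methoxymethoxy)phenyl]-7-[4-(TBSO)phenyl]hept-2-en-1-yl}phenyl acetate | COCOc1cc(OC)cc(OCOC)c1[C@H](/C=C/C[C@@H](O[Si](C)(C)C(C)(C)C)CCc1ccc(O[Si](C)(C)C(C)(C)C)cc1)c1ccc(OC(C)=O)cc1
F8 | step 12 | 4-{(1R,2E,5S)-1-(2,6-dihydroxy-4-methoxyphenyl)-5-(TBSO)-7-[4-(TBSO)phenyl]hept-2-en-1-yl}phenyl acetate | COc1cc(O)c([C@H](/C=C/C[C@@H](O[Si](C)(C)C(C)(C)C)CCc2ccc(O[Si](C)(C)C(C)(C)C)cc2)c2ccc(OC(C)=O)cc2)c(O)c1
F9 | step 11 | 4-{(1E,3R,5S)-3-hydroxy-5-(TBSO)-7-[4-(TBSO)phenyl]hept-1-en-1-yl}phenyl acetate | CC(=O)Oc1ccc(/C=C/[C@H](O)C[C@@H](O[Si](C)(C)C(C)(C)C)CCc2ccc(O[Si](C)(C)C(C)(C)C)cc2)cc1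
F10 | step 11 | 4-{(1E,3R,5S)-3-[(methoxycarbonyl)oxy]-5-(TBSO)-7-[4-(TBSO)phenyl]hept-1-en-1-yl}phenyl acetate | CC(=O)Oc1ccc(/C=C/[C@H](OC(=O)OC)C[C@@H](O[Si](C)(C)C(C)(C)C)CCc2ccc(O[Si](C)(C)C(C)(C)C)cc2)cc1
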